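Ring B is not introduced as an arene. Its 3-OMe/4-OH/5-OMe array is mirror-symmetric about the C1–C4 axis, which is the oxygen pattern of a 5-substituted cyclohexane-1,3-dione carrying a third oxygen on C2. The route therefore grows that dione on the end of the C7 chain: in one operation dimethyl malonate adds to an (E)-enone and the ring closes by Claisen acylation, forging two C–C bonds of ring B, after which hydrolysis and decarboxylation leave the symmetric dione. The enone precursor already holds the syn (3R,5S) diol as an acetonide and ring A as its benzyl ether; oxygenation at C2, aromatisation and protecting-group exchange follow.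

Key step: step 6

Assumption: the diisopinocampheylboron enolate of a methyl ketone made from (−)-Ipc2BCl is taken to attack the re face of an unbranched aldehyde; were the opposite sense found, (+)-Ipc2BCl would be used with no other change.

Names: C1–C7 are the heptane carbons of the target, C1 on ring A. "Acetonide arm" means 2-{(4S,6R)-6-[2-(4-benzyloxy-3-methoxyphenyl)ethyl]-2,2-dimethyl-1,3-dioxan-4-yl}ethyl, that is C6–C7 hanging from the syn (3R,5S) acetonide.

Step 1
Reactants: 1 zingerone [4-(4-hydroxy-3-methoxyphenyl)butan-2-one]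
Product: 2 4-(4-benzyloxy-3-methoxyphenyl)butan-2-one
Conditions: BnBr, K2CO3, acetone, reflux
Reagents that add atoms: benzyl bromide, BrCc1ccccc1
Why: Williamson ether synthesis, in which K2CO3 ionises only the phenol and the phenoxide displaces bromide from the benzylic halide while the ketone is not enolised.

Step 2
Reactants: 2 4-(4-benzyloxy-3-methoxyphenyl)butan-2-one; 3 pent-4-enal
Product: 5 (5S)-1-(4-benzyloxy-3-methoxyphenyl)-5-hydroxynon-8-en-3-one, via boron enolate 4 (not isolated)
Conditions: (−)-Ipc2BCl, Et3N, Et2O, 0 °C; then 3, −78 to −20 °C; then MeOH, pH 7 buffer, 30% H2O2, 0 °C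
Reagents that add atoms: none
Why: Diisopinocampheylboron-mediated aldol reaction, in which Ipc2BCl/Et3N enolises the ketone on its CH3 side and the chiral enolate adds through a closed cyclic transition state whose isopinocampheyl ligands direct attack to the re face of pent-4-enal, which should set C5 as (S).

Step 3
Reactants: 5 (5S)-1-(4-benzyloxy-3-methoxyphenyl)-5-hydroxynon-8-en-3-one
Product: 7 (3R,5S)-1-(4-benzyloxy-3-methoxyphenyl)non-8-ene-3,5-diol, via diethylboron chelate 6 (not isolated)
Conditions: Et2BOMe, THF/MeOH (4:1), −78 °C; NaBH4, −78 °C; then pH 7 buffer, MeOH co-evaporation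
Reagents that add atoms: none
Why: Narasaka–Prasad reduction, in which boron ties the C5 oxygen and the C3 carbonyl into a six-membered chelate with the C5 substituent pseudo-equatorial and borohydride adds axially through a chair-like transition state, which should set C3 as (R), syn to C5.

Step 4
Reactants: 7 (3R,5S)-1-(4-benzyloxy-3-methoxyphenyl)non-8-ene-3,5-diol
Product: 8 (4R,6S)-4-[2-(4-benzyloxy-3-methoxyphenyl)ethyl]-6-(but-3-en-1-yl)-2,2-dimethyl-1,3-dioxane
Conditions: 2,2-dimethoxypropane, PPTS (cat.), CH2Cl2, rt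
Reagents that add atoms: 2,2-dimethoxypropane, COC(C)(C)OC
Why: Acid-catalysed transketalisation, favoured because the syn 1,3-diol closes to a chair 1,3-dioxane with both chain substituents equatorial and no C–O bond at a stereocentre is broken.

Step 5
Reactants: 8 (4R,6S)-4-[2-(4-benzyloxy-3-methoxyphenyl)ethyl]-6-(but-3-en-1-yl)-2,2-dimethyl-1,3-dioxane; 9 methyl vinyl ketone (but-3-en-2-one)
Product: 10 (E)-6-{(4S,6R)-6-[2-(4-benzyloxy-3-methoxyphenyl)ethyl]-2,2-dimethyl-1,3-dioxan-4-yl}hex-3-en-2-one
Conditions: RuCl2(H2IMes)(=CH-C6H4-2-OiPr) (second-generation Hoveyda–Grubbs catalyst, 5 mol%), 9 (4 equiv), CH2Cl2, 40 °C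
Reagents that add atoms: none
Why: Olefin cross-metathesis, selective because the unhindered terminal alkene pairs with the electron-poor vinyl ketone, which barely homodimerises, and loss of ethylene leaves the thermodynamically favoured (E)-enone.

Step 6
Reactants: 10 (E)-6-{(4S,6R)-6-[2-(4-benzyloxy-3-methoxyphenyl)ethyl]-2,2-dimethyl-1,3-dioxan-4-yl}hex-3-en-2-one; 11 dimethyl malonate
Product: 15 5-(acetonide arm)cyclohexane-1,3-dione, via Michael adduct 12 (not isolated), via cyclised methyl ester 13 (not isolated), via dioxo acid 14 (not isolated)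
Conditions: NaOMe, MeOH, reflux; then 2 M NaOH aq, reflux; then AcOH to pH 4–5, 60 °C
Reagents that add atoms: none
Why: Sodium dimethyl malonate adds in conjugate fashion to the enone carbon that becomes C1 of ring B, the methyl ketone of adduct 12 is enolised on its CH3 side and that enolate attacks one malonate ester carbonyl with loss of methoxide to give 13; hydroxide then saponifies the remaining ester and acid 14 loses CO2 once the mixture is brought to pH 4–5. The closest known reaction type is the malonate Michael–Claisen (Dieckmann-type) annulation of β-alkyl enones to 5-alkylcyclohexane-1,3-diones. The ring closes by a 6-(enolendo)-exo-trig acyl substitution, the only productive closure because the other ketone enolate could form only a four-membered ring, and it is driven by deprotonation of the new β-diketone. No stereocentre is created in 15, since the chain-bearing ring carbon lies on the mirror plane of the dione and the transient centres of 12–14 vanish on decarboxylation, while C3 and C5 are ether carbons without an acidic neighbour and stay as set. The selectivity needed is regiochemical, 1,4- over 1,2-addition and closure through the CH3-side enolate, and it is secured by the soft, reversibly adding malonate anion and by the thermodynamic sink of the dione enolate. The acetonide and the benzyl ether are inert to methoxide and hydroxide, and the decarboxylation is run only weakly acidic so that the ketal should survive.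

Step 7
Reactants: 15 5-(acetonide arm)cyclohexane-1,3-dione
Product: 16 2-diazo-5-(acetonide arm)cyclohexane-1,3-dione
Conditions: p-ABSA, Et3N, MeCN, 0 °C to rt
Reagents that add atoms: 4-acetamidobenzenesulfonyl azide (p-ABSA), CC(=O)Nc1ccc(cc1)S(=O)(=O)N=[N+]=[N-]
Why: Regitz diazo transfer, in which the methylene between the two carbonyls, the only carbon acid of that strength in 15, is deprotonated and its enolate takes the terminal nitrogen of the sulfonyl azide and expels the sulfonamide.

Step 8
Reactants: 16 2-diazo-5-(acetonide arm)cyclohexane-1,3-dione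
Product: 17 2-benzyloxy-3-hydroxy-5-(acetonide arm)cyclohex-2-en-1-one (enol form of the 2-benzyloxy dione)
Conditions: BnOH (5 equiv), Rh2(OAc)4 (2 mol%), ClCH2CH2Cl, 80 °C
Reagents that add atoms: benzyl alcohol, OCc1ccccc1
Why: Rhodium-carbenoid O–H insertion, in which Rh2(OAc)4 extrudes N2, the electrophilic diacyl carbenoid is captured by the oxygen of the excess alcohol and proton transfer in the oxonium ylide places the benzyl ether on the carbon that becomes C4 of ring B.

Step 9
Reactants: 17 2-benzyloxy-3-hydroxy-5-(acetonide arm)cyclohex-2-en-1-one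
Product: 18 2-benzyloxy-3-methoxy-5-(acetonide arm)cyclohex-2-en-1-one (both epimers at the chain-bearing ring carbon)
Conditions: TMSCHN2, toluene/MeOH (4:1), 0 °C to rt
Reagents that add atoms: trimethylsilyldiazomethane, C[Si](C)(C)C=[N+]=[N-]
Why: O-Methylation of a vinylogous acid by a diazoalkane, in which the acidic enol protonates the reagent and the methyldiazonium ion is captured at oxygen; the symmetric dione gives one constitution from either enol oxygen, and the ring stereocentre that appears as an epimer mixture is erased in step 10.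

Step 10
Reactants: 18 2-benzyloxy-3-methoxy-5-(acetonide arm)cyclohex-2-en-1-one
Product: 21 2-benzyloxy-3-methoxy-5-(acetonide arm)phenol, via silyl dienol ether 19 (not isolated), via cyclohexadienone 20 (not isolated)
Conditions: LiN(iPr)2, THF, −78 °C; TMSCl; then Pd(OAc)2 (1.1 equiv), MeCN, rt
Reagents that add atoms: none
Why: Saegusa–Ito oxidation followed by tautomerisation, in which the kinetic α′ proton of the vinylogous ester is removed, the silyl dienol ether is palladated at that carbon, β-hydride elimination gives the cross-conjugated dienone and this keto tautomer aromatises to the phenol.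

Step 11
Reactants: 21 2-benzyloxy-3-methoxy-5-(acetonide arm)phenol
Product: 22 2-benzyloxy-1,3-dimethoxy-5-(acetonide arm)benzene
Conditions: MeI, K2CO3, DMF, rt
Reagents that add atoms: iodomethane, CI
Why: Williamson ether synthesis at the only acidic site, the new phenol, which completes the OMe/OBn/OMe array of ring B.

Step 12
Reactants: 22 2-benzyloxy-1,3-dimethoxy-5-(acetonide arm)benzene
Product: 23 (3R,5S)-1-(4-benzyloxy-3-methoxyphenyl)-7-(4-benzyloxy-3,5-dimethoxyphenyl)heptane-3,5-diol
Conditions: p-TsOH·H2O (10 mol%), MeOH, rt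
Reagents that add atoms: none
Why: Acid-catalysed transketalisation in methanol, which exchanges the isopropylidene ketal without breaking a C–O bond at C3 or C5, so the configuration is kept, and leaves aryl benzyl and methyl ethers intact.

Step 13
Reactants: 23 (3R,5S)-1-(4-benzyloxy-3-methoxyphenyl)-7-(4-benzyloxy-3,5-dimethoxyphenyl)heptane-3,5-diol
Product: 24 (3R,5S)-1-(4-benzyloxy-3-methoxyphenyl)-7-(4-benzyloxy-3,5-dimethoxyphenyl)heptane-3,5-diyl diacetate
Conditions: Ac2O, pyridine, DMAP (cat.), CH2Cl2, rt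
Reagents that add atoms: acetic anhydride, CC(=O)OC(C)=O
Why: DMAP-catalysed acylation of both secondary alcohols with retention, with no phenol free to compete because both are still benzylated.

Step 14
Reactants: 24 (3R,5S)-1-(4-benzyloxy-3-methoxyphenyl)-7-(4-benzyloxy-3,5-dimethoxyphenyl)heptane-3,5-diyl diacetate
Product: 25 (3R,5S)-1-(4-hydroxy-3-methoxyphenyl)-7-(4-hydroxy-3,5-dimethoxyphenyl)heptane-3,5-diyl diacetate (CNP0327377.1)
Conditions: H2 (1 atm), 10% Pd/C, EtOAc, rt
Reagents that add atoms: none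
Why: Catalytic hydrogenolysis, which cleaves both aryl benzyl ethers at the benzylic C–O bond while alkyl acetates, aryl methyl ethers and the non-benzylic C3 and C5 C–O bonds are inert under neutral conditions.

Compound list
1 | zingerone, 4-(4-hydroxy-3-methoxyphenyl)butan-2-one | CC(=O)CCc1ccc(O)c(OC)c1 | starting material
2 | 4-(4-benzyloxy-3-methoxyphenyl)butan-2-one | CC(=O)CCc1ccc(OCc2ccccc2)c(OC)c1 | intermediate
3 | pent-4-enal | C=CCCC=O | starting material
4 | diisopinocampheylboron enolate of 2, boron on oxygen, terminal CH2= (not isolated) | C=C(CCc1ccc(OCc2ccccc2)c(OC)c1)OB([C@@H]1C[C@@H]2C[C@H]([C@H]1C)C2(C)C)[C@@H]1C[C@@H]2C[C@H]([C@H]1C)C2(C)C | intermediate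
5 | (5S)-1-(4-benzyloxy-3-methoxyphenyl)-5-hydroxynon-8-en-3-one | COc1cc(CCC(=O)C[C@@H](O)CCC=C)ccc1OCc1ccccc1 | intermediate
6 | O-diethylboryl chelate of 5 (not isolated) | COc1cc(CCC(=O)C[C@@H](OB(CC)CC)CCC=C)ccc1OCc1ccccc1 | intermediate
7 | (3R,5S)-1-(4-benzyloxy-3-methoxyphenyl)non-8-ene-3,5-diol, syn | COc1cc(CC[C@@H](O)C[C@@H](O)CCC=C)ccc1OCc1ccccc1 | intermediate
8 | (4R,6S)-4-[2-(4-benzyloxy-3-methoxyphenyl)ethyl]-6-(but-3-en-1-yl)-2,2-dimethyl-1,3-dioxane | COc1cc(CC[C@@H]2C[C@H](CCC=C)OC(C)(C)O2)ccc1OCc1ccccc1 | intermediate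
9 | methyl vinyl ketone | C=CC(C)=O | starting material
10 | (E)-6-{(4S,6R)-6-[2-(4-benzyloxy-3-methoxyphenyl)ethyl]-2,2-dimethyl-1,3-dioxan-4-yl}hex-3-en-2-one | COc1cc(CC[C@@H]2C[C@H](CC/C=C/C(C)=O)OC(C)(C)O2)ccc1OCc1ccccc1 | intermediate
11 | dimethyl malonate | COC(=O)CC(=O)OC | starting material
12 | dimethyl 2-[4-oxo-1-(acetonide arm)pentan-2-yl]malonate, Michael adduct, epimers at the new carbon (not isolated) | COc1cc(CC[C@@H]2C[C@H](CCC(CC(C)=O)C(C(=O)OC)C(=O)OC)OC(C)(C)O2)ccc1OCc1ccccc1 | intermediate
13 | methyl 2,4-dioxo-6-(acetonide arm)cyclohexane-1-carboxylate, present as its sodium enolate (not isolated) | COc1cc(CC[C@@H]2C[C@H](CCC3CC(=O)CC(=O)C3C(=O)OC)OC(C)(C)O2)ccc1OCc1ccccc1 | intermediate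
14 | 2,4-dioxo-6-(acetonide arm)cyclohexane-1-carboxylic acid (not isolated) | COc1cc(CC[C@@H]2C[C@H](CCC3CC(=O)CC(=O)C3C(=O)O)OC(C)(C)O2)ccc1OCc1ccccc1 | intermediate
15 | 5-(acetonide arm)cyclohexane-1,3-dione | COc1cc(CC[C@@H]2C[C@H](CCC3CC(=O)CC(=O)C3)OC(C)(C)O2)ccc1OCc1ccccc1 | intermediate
16 | 2-diazo-5-(acetonide arm)cyclohexane-1,3-dione | COc1cc(CC[C@@H]2C[C@H](CCC3CC(=O)C(=[N+]=[N-])C(=O)C3)OC(C)(C)O2)ccc1OCc1ccccc1 | intermediate
17 | 2-benzyloxy-3-hydroxy-5-(acetonide arm)cyclohex-2-en-1-one | COc1cc(CC[C@@H]2C[C@H](CCC3CC(=O)C(OCc4ccccc4)=C(O)C3)OC(C)(C)O2)ccc1OCc1ccccc1 | intermediate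
18 | 2-benzyloxy-3-methoxy-5-(acetonide arm)cyclohex-2-en-1-one, epimer mixture at the ring carbon | COc1cc(CC[C@@H]2C[C@H](CCC3CC(=O)C(OCc4ccccc4)=C(OC)C3)OC(C)(C)O2)ccc1OCc1ccccc1 | intermediate
19 | 2-benzyloxy-3-methoxy-1-(trimethylsilyloxy)-5-(acetonide arm)cyclohexa-1(6),2-diene (not isolated) | COc1cc(CC[C@@H]2C[C@H](CCC3C=C(O[Si](C)(C)C)C(OCc4ccccc4)=C(OC)C3)OC(C)(C)O2)ccc1OCc1ccccc1 | intermediate
20 | 2-benzyloxy-3-methoxy-5-(acetonide arm)cyclohexa-2,5-dien-1-one, keto tautomer of 21 (not isolated) | COc1cc(CC[C@@H]2C[C@H](CCC3=CC(=O)C(OCc4ccccc4)=C(OC)C3)OC(C)(C)O2)ccc1OCc1ccccc1 | intermediate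
21 | 2-benzyloxy-3-methoxy-5-(acetonide arm)phenol | COc1cc(CC[C@@H]2C[C@H](CCc3cc(O)c(OCc4ccccc4)c(OC)c3)OC(C)(C)O2)ccc1OCc1ccccc1 | intermediate
22 | 2-benzyloxy-1,3-dimethoxy-5-(acetonide arm)benzene | COc1cc(CC[C@@H]2C[C@H](CCc3cc(OC)c(OCc4ccccc4)c(OC)c3)OC(C)(C)O2)ccc1OCc1ccccc1 | intermediate
23 | (3R,5S)-1-(4-benzyloxy-3-methoxyphenyl)-7-(4-benzyloxy-3,5-dimethoxyphenyl)heptane-3,5-diol | COc1cc(CC[C@@H](O)C[C@@H](O)CCc2cc(OC)c(OCc3ccccc3)c(OC)c2)ccc1OCc1ccccc1 | intermediate
24 | (3R,5S)-1-(4-benzyloxy-3-methoxyphenyl)-7-(4-benzyloxy-3,5-dimethoxyphenyl)heptane-3,5-diyl diacetate | COc1cc(CC[C@H](C[C@H](CCc2cc(OC)c(OCc3ccccc3)c(OC)c2)OC(C)=O)OC(C)=O)ccc1OCc1ccccc1 | intermediate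
25 | (3R,5S)-1-(4-hydroxy-3-methoxyphenyl)-7-(4-hydroxy-3,5-dimethoxyphenyl)heptane-3,5-diyl diacetate | COc1cc(CC[C@H](C[C@H](CCc2cc(OC)c(O)c(OC)c2)OC(C)=O)OC(C)=O)ccc1O | target

Total step count: 14. Longest linear sequence: 14 steps (1 to 25); compounds 3, 9 and 11 are bought.

Steps most likely to fail

Step 2. The boron enolate may discriminate too weakly between the two faces of an unbranched aldehyde, which would erode the enantiomeric purity of everything downstream. The fallback moves the asymmetric step to a catalytic ketone hydrogenation. It sets out from ketone 2, which would be C-carboxylated on its methyl group (NaH, dimethyl carbonate, THF, reflux) to methyl 5-(4-benzyloxy-3-methoxyphenyl)-3-oxopentanoate F1. Hydrogenation over RuCl2[(R)-BINAP] in MeOH should give methyl (3R)-5-(4-benzyloxy-3-methoxyphenyl)-3-hydroxypentanoate F2, the configuration of C3 now being set by the ligand. Treatment with MeONHMe·HCl and iPrMgCl (THF, −20 °C) would give the Weinreb amide (3R)-5-(4-benzyloxy-3-methoxyphenyl)-3-hydroxy-N-methoxy-N-methylpentanamide F3. But-3-enylmagnesium bromide would convert it into (3R)-1-(4-benzyloxy-3-methoxyphenyl)-3-hydroxynon-8-en-5-one F4. Reduction as in step 3, through the diethylboron chelate of that ketone F5, sets C5 syn and comes back to the route at diol 7.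

Step 6. The ketal may be partly hydrolysed during the acidification that triggers decarboxylation, or the sequence may stall after conjugate addition so that the open adduct is saponified instead of cyclised. The fallback splits the operation and removes the extra carboxyl carbon without acid. It sets out from enone 10, which with diallyl malonate and NaH (THF, rt, then reflux) would give the Michael adduct diallyl 2-[4-oxo-1-(acetonide arm)pentan-2-yl]malonate F6. Under the same base this closes to allyl 2,4-dioxo-6-(acetonide arm)cyclohexane-1-carboxylate F7, which is isolated after neutral work-up. Pd(PPh3)4 with morpholine (THF, rt) would then pass the allyl group to the amine, and the liberated acid 14 loses CO2 at neutral pH, coming back to the route at dione 15.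

Step 8. The rhodium carbenoid may be diverted from O–H insertion into Wolff-type ring contraction or into attack on the electron-rich arenes or the ketal oxygens. The fallback carries the central oxygen into the annulation and avoids the carbenoid altogether. It sets out from alkene 8, which would undergo cross-metathesis (catalyst of step 5) with 1-(benzyloxy)but-3-en-2-one F8, made from 2-(benzyloxy)-N-methoxy-N-methylacetamide and vinylmagnesium bromide, to give (E)-1-benzyloxy-6-{(4S,6R)-6-[2-(4-benzyloxy-3-methoxyphenyl)ethyl]-2,2-dimethyl-1,3-dioxan-4-yl}hex-3-en-2-one F9. Under the conditions of step 6 malonate would add to give dimethyl 2-[5-benzyloxy-4-oxo-1-(acetonide arm)pentan-2-yl]malonate F10. The ketone, now enolised on its benzyloxymethyl side, would close the ring to methyl 3-benzyloxy-2,4-dioxo-6-(acetonide arm)cyclohexane-1-carboxylate F11. Saponification to 3-benzyloxy-2,4-dioxo-6-(acetonide arm)cyclohexane-1-carboxylic acid F12 and loss of CO2 come back to the route at compound 17, so that steps 7 and 8 are not needed.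

Further compounds
F1 | step 2 | methyl 5-(4-benzyloxy-3-methoxyphenyl)-3-oxopentanoate | COC(=O)CC(=O)CCc1ccc(OCc2ccccc2)c(OC)c1
F2 | step 2 | methyl (3R)-5-(4-benzyloxy-3-methoxyphenyl)-3-hydroxypentanoate | COC(=O)C[C@H](O)CCc1ccc(OCc2ccccc2)c(OC)c1
F3 | step 2 | (3R)-5-(4-benzyloxy-3-methoxyphenyl)-3-hydroxy-N-methoxy-N-methylpentanamide | CON(C)C(=O)C[C@H](O)CCc1ccc(OCc2ccccc2)c(OC)c1
F4 | step 2 | (3R)-1-(4-benzyloxy-3-methoxyphenyl)-3-hydroxynon-8-en-5-one | C=CCCC(=O)C[C@H](O)CCc1ccc(OCc2ccccc2)c(OC)c1
F5 | step 2 | O-diethylboryl chelate of F4 | C=CCCC(=O)C[C@H](OB(CC)CC)CCc1ccc(OCc2ccccc2)c(OC)c1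
F6 | step 6 | diallyl 2-[4-oxo-1-(acetonide arm)pentan-2-yl]malonate | COc1cc(CC[C@@H]2C[C@H](CCC(CC(C)=O)C(C(=O)OCC=C)C(=O)OCC=C)OC(C)(C)O2)ccc1OCc1ccccc1
F7 | step 6 | allyl 2,4-dioxo-6-(acetonide arm)cyclohexane-1-carboxylate | COc1cc(CC[C@@H]2C[C@H](CCC3CC(=O)CC(=O)C3C(=O)OCC=C)OC(C)(C)O2)ccc1OCc1ccccc1
F8 | step 8 | 1-(benzyloxy)but-3-en-2-one | C=CC(=O)COCc1ccccc1
F9 | step 8 | (E)-1-benzyloxy-6-{(4S,6R)-6-[2-(4-benzyloxy-3-methoxyphenyl)ethyl]-2,2-dimethyl-1,3-dioxan-4-yl}hex-3-en-2-one | COc1cc(CC[C@@H]2C[C@H](CC/C=C/C(=O)COCc3ccccc3)OC(C)(C)O2)ccc1OCc1ccccc1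
F10 | step 8 | dimethyl 2-[5-benzyloxy-4-oxo-1-(acetonide arm)pentan-2-yl]malonate | COc1cc(CC[C@@H]2C[C@H](CCC(CC(=O)COCc3ccccc3)C(C(=O)OC)C(=O)OC)OC(C)(C)O2)ccc1OCc1ccccc1
F11 | step 8 | methyl 3-benzyloxy-2,4-dioxo-6-(acetonide arm)cyclohexane-1-carboxylate | COc1cc(CC[C@@H]2C[C@H](CCC3CC(=O)C(OCc4ccccc4)C(=O)C3C(=O)OC)OC(C)(C)O2)ccc1OCc1ccccc1
F12 | step 8 | 3-benzyloxy-2,4-dioxo-6-(acetonide arm)cyclohexane-1-carboxylic acid | COc1cc(CC[C@@H]2C[C@H](CCC3CC(=O)C(OCc4ccccc4)C(=O)C3C(=O)O)OC(C)(C)O2)ccc1OCc1ccccc1
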